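1. Which recipe ends with more target, winter or midnight? The answer sets the next charge.

| flask | substrate | remark | time |
|---|---|---|---|
| red | 0.0057 M | run made earlier |  |
| teal | 0.028 M | run made earlier |  |
| winter | 0.031 M |  | 25 h |
| midnight | 0.0080 M |  | 80 h |

- red (time / h: target / %, substrate / %): 1.33: 0.4, 99.8; 2.50: 0.3, 99.7; 5.00: 0.2, 99.5; 10.0: 0.8, 99.1; 20.0: 2.8, 97.0
- teal (time / h: target / %, substrate / %): 1.50: 0, 99.8; 4.00: 0.8, 99.6; 8.00: 4.2, 95.5; 12.0: 21.0, 79.6; 20.0: 81.5, 18.0

(each reading ± 0.3 percentage points)

- which one finishes higher in amount of target, in percent of the substrate charged ("neither" within 2 percentage points) (winter / midnight / neither)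
- amount of target at the end, in percent of the substrate charged, winter
- amount of target at the end, in percent of the substrate charged, midnight

- a reading or a percentage of target counts all its forms, free or not

2. If target makes more target (autocatalysis), the odds, target over substrate, should multiply steadily, at a rate proportional to the charge. Teal from 8.00 h to 12.0 h gives a log-odds slope of 0.448 h⁻¹.

3. Kept up, that line leaves teal 9.53% substrate at 20.0 h, but the reading is 18.0%, more. This reckoning therefore assumes a brake: working target stops at a ceiling, and substrate then falls first-order (pseudo-first-order), at the slope times the ceiling's fraction of the charge. Guess half the charge and match the last teal reading: this gives 45.4%. Going round once more gives 45.6%. So the ceiling, the highest [target] that keeps working, reads 12.8 mM.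

4. Midnight's charge of 8 mM lies below that, so in this reckoning its line runs free. Winter meets the ceiling at 41.2% of its charge.

5. Teal's line runs back to log-odds −6.71 at the start. Taking a steady trickle as the seed, starting odds go inversely with the charge. By this reckoning winter reaches the ceiling at about 13.0 h and ends near 94.9%. Midnight ends near 99.2%. The lead of 4.3 percentage points exceeds the margin, so midnight gets charged.

6. The forecast differs, with neither, 97% for winter and 98.5% for midnight: “Both are essentially finished”.

Winter ends at 95.1% and midnight at 99.2%, so midnight ends higher.

    substrate + target → 2 target (k = 0.00440 L mol⁻¹ s⁻¹)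
    substrate → target (k = 1.60 × 10⁻⁷ s⁻¹)
    crystals ⇌ target, rate k3*(cs3 - [target]) while solid is left; crystals form when [target] > cs3 (solubility = 13.0 mM, k = 0.00680 s⁻¹)

At 25.0 h winter holds 53.1% crystals, counted in its target, while midnight at 80.0 h holds 0%. Winter's target less the ceiling's share of its charge is 53.9%, set beside those crystals.

Read winter at 15 h instead: the ceiling reckoning gives 60.8% target. The computed value is 61.2%, with 18.9% crystals.

The earlier runs and the new flask are simulated for an exercise, noise included.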